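**Assumption:** the SMILES is taken literally, i.e. the all-cis (2R,3S,5R)-oxane (O1, C2 aryl, C3 cinnamyl, C5 carbinol arm, C6) with an (R)-carbinol. TBS = tert-butyldimethylsilyl, TES = triethylsilyl, Cb = N,N-diisopropylcarbamoyl.

## Retrosynthetic overview

1. Target ⇒ base methanolysis of the protected precursor ⇒ styrene cross-metathesis on a C3-allyl oxane ⇒ C3-acetaldehyde ⇒ (Z)-enol carbamate, a masked aldehyde.
2. The oxane is the only ring and is closed after the key step by O1–C6 Williamson etherification of an acyclic triol. C2 is not touched, so the all-cis ring follows from the acyclic stereotriad.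
3. Key bond C2–C3: a titanated (E)-alkenyl carbamate (homoenolate equivalent of the C3–CH2–CHO arm) adds to 4-(TBSO)benzaldehyde. This joins an aldehyde carbon to the β-carbon of a latent aldehyde and sets C2/C3 anti.
4. C5 and the carbinol carbon come from a MgCl2-catalysed anti-aldol of an N-acyloxazolidinone with the same aldehyde; reduction then gives C6–OH.
5. The (E)-allylic carbamate is put in by cross-metathesis of the N-pent-4-enoyl imide with (Z)-but-2-ene-1,4-diyl biscarbamate, itself made from the diol and two equivalents of the carbamoyl chloride.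

## Route

**Step 1**
Reactants: 1 (Z)-but-2-ene-1,4-diol; 2 N,N-diisopropylcarbamoyl chloride
Product: 3 (Z)-but-2-ene-1,4-diyl bis(N,N-diisopropylcarbamate)
Conditions: NaH (2.3 equiv), 2 (2.2 equiv in all), THF, 0 °C → reflux
Reagents that add atoms: N,N-diisopropylcarbamoyl chloride (second equivalent) CC(C)N(C(C)C)C(Cl)=O
Why: Double O-carbamoylation of the dialkoxide (acyl substitution, one molecule of 2 per hydroxyl, two in all) gives the symmetrical internal olefin that serves as metathesis donor of the CH2–OCb terminus; no stereocentre is formed.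

**Step 2**
Reactants: 4 (R)-4-benzyl-1,3-oxazolidin-2-one; 5 pent-4-enoyl chloride
Product: 6 (R)-4-benzyl-3-(pent-4-enoyl)-1,3-oxazolidin-2-one
Conditions: n-BuLi, THF, −78 °C; then 5, −78 → 0 °C
Reagents that add atoms: none
Why: N-acylation of the lithiated oxazolidinone installs the chiral imide that controls the aldol step.

**Step 3**
Reactants: 6 (R)-4-benzyl-3-(pent-4-enoyl)-1,3-oxazolidin-2-one; 3 (Z)-but-2-ene-1,4-diyl bis(N,N-diisopropylcarbamate)
Product: 7 (E)-6-[(R)-4-benzyl-2-oxo-1,3-oxazolidin-3-yl]-6-oxohex-2-en-1-yl N,N-diisopropylcarbamate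
Conditions: 3 (2 equiv), second-generation Hoveyda–Grubbs catalyst (5 mol%), CH2Cl2, 40 °C
Reagents that add atoms: none
Why: Olefin cross-metathesis of the terminal alkene with the symmetrical allylic biscarbamate gives the disubstituted alkene under thermodynamic control, (E) favoured (about 9:1 expected), and the (E)-isomer needed for anti selectivity in step 7 is enriched by crystallisation or by chromatography on AgNO3-impregnated silica.

**Step 4**
Reactants: 7 (E)-6-[(R)-4-benzyl-2-oxo-1,3-oxazolidin-3-yl]-6-oxohex-2-en-1-yl N,N-diisopropylcarbamate; 8 4-[(tert-butyldimethylsilyl)oxy]benzaldehyde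
Product: 10 anti-aldol adduct (2E,5S,6R)-5-[(R)-4-benzyl-2-oxo-1,3-oxazolidine-3-carbonyl]-6-hydroxy-6-[4-(TBSO)phenyl]hex-2-en-1-yl N,N-diisopropylcarbamate, via trimethylsilyl ether 9 (not isolated)
Conditions: MgCl2 (20 mol%), Et3N, TMSCl, EtOAc, rt; then PPTS (cat.), MeOH, 0 °C
Reagents that add atoms: none
Why: Evans MgCl2-catalysed direct anti-aldol reaction, in which soft enolisation gives the chelated (Z)-magnesium enolate, the aldehyde adds to the face away from the benzyl group through a boat-like transition state and silylation turns the catalyst over, so that C5 and the carbinol carbon are set anti in the sense dictated by the (R)-auxiliary before the trimethylsilyl ether is methanolysed.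

**Step 5**
Reactants: 10 anti-aldol adduct
Product: 11 (2E,5R,6R)-6-hydroxy-5-(hydroxymethyl)-6-[4-(TBSO)phenyl]hex-2-en-1-yl N,N-diisopropylcarbamate
Conditions: LiBH4, MeOH (1 equiv), THF, 0 °C
Reagents that add atoms: none
Why: Reductive cleavage of the imide by hydride attack at the exocyclic carbonyl frees C6 as CH2OH and returns the auxiliary, while the carbamate, the aryl silyl ether and both stereocentres are untouched.

**Step 6**
Reactants: 11 (2E,5R,6R)-6-hydroxy-5-(hydroxymethyl)-6-[4-(TBSO)phenyl]hex-2-en-1-yl N,N-diisopropylcarbamate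
Product: 12 (2E,5R,6R)-6-(TESO)-5-[(TESO)methyl]-6-[4-(TBSO)phenyl]hex-2-en-1-yl N,N-diisopropylcarbamate
Conditions: TESCl (2.5 equiv), imidazole, DMF, 0 °C → rt
Reagents that add atoms: chlorotriethylsilane CC[Si](Cl)(CC)CC
Why: Silylation of both hydroxyls (one molecule of chlorotriethylsilane each) removes the acidic protons before the organolithium step, with groups that later leave under weak acid while the aryl TBS ethers stay.

**Step 7 (key step)**
Reactants: 12 (2E,5R,6R)-6-(TESO)-5-[(TESO)methyl]-6-[4-(TBSO)phenyl]hex-2-en-1-yl N,N-diisopropylcarbamate; 8 4-[(tert-butyldimethylsilyl)oxy]benzaldehyde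
Product: 16 triol (1Z,3R,5R,6R)-6-hydroxy-3-[(R)-hydroxy{4-(TBSO)phenyl}methyl]-5-(hydroxymethyl)-6-[4-(TBSO)phenyl]hex-1-en-1-yl N,N-diisopropylcarbamate, via lithium sparteine complex 13 (not isolated), via allyltitanium triisopropoxide 14 (not isolated), via bis-triethylsilyl adduct 15 (not isolated)
Conditions: n-BuLi (1.3 equiv), (+)-sparteine (1.4 equiv), toluene, −78 °C, 3 h; Ti(OiPr)4 (4 equiv), −78 °C; 8 (1.5 equiv), −78 → −40 °C; aq. potassium sodium tartrate; then AcOH–THF–H2O (3:1:1), rt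
Reagents that add atoms: none
Why: Hoppe homoaldol reaction, in which carbamate-directed, diamine-controlled allylic lithiation gives an α-oxyallyl anion (the β-carbon of a masked aldehyde made nucleophilic), lithium–titanium exchange goes with inversion and the allyltitanium adds through its γ-carbon to the aldehyde in a closed chair transition state (aldehyde aryl equatorial, carbamoyloxy axial), which gives the (Z)-enol carbamate with C3 and C2 anti in the absolute sense fixed by (+)-sparteine, after which aqueous acetic acid removes the two TES groups.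

**Step 8**
Reactants: 16 triol
Product: 18 (Z)-2-{(2R,3R,5R)-5-[(R)-hydroxy{4-(TBSO)phenyl}methyl]-2-[4-(TBSO)phenyl]oxan-3-yl}ethenyl N,N-diisopropylcarbamate, via primary tosylate 17 (not isolated)
Conditions: TsCl (1.05 equiv), pyridine, CH2Cl2, 0 °C; then KN(SiMe3)2 (3 equiv), THF, −20 → 0 °C
Reagents that add atoms: none
Why: Selective sulfonylation of the only primary hydroxyl followed by intramolecular Williamson etherification (6-exo-tet by the C2 alkoxide, much faster than 4-exo-tet oxetane closure by the other benzylic alkoxide) forms the oxane at the CH2 carbon, so C2 keeps its configuration and the 2,3,5-all-cis ring results.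

**Step 9**
Reactants: 18 oxane enol carbamate
Product: 19 2-{(2R,3R,5R)-5-[(R)-hydroxy{4-(TBSO)phenyl}methyl]-2-[4-(TBSO)phenyl]oxan-3-yl}acetaldehyde
Conditions: Hg(OAc)2 (20 mol%), AcOH (5 equiv), THF–H2O (4:1), 35 °C
Reagents that add atoms: water O
Why: Mercury diacetate-catalysed hydrolysis of the enol carbamate (oxymercuration at the oxygen-bearing carbon, collapse of the hemiacetal carbamate to the aldehyde with loss of carbamic acid, protodemercuration) unmasks the aldehyde under acetic acid buffering that is too weak to ionise the cis-2-aryl ether or the benzylic alcohol.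

**Step 10**
Reactants: 19 oxanyl acetaldehyde
Product: 20 (2R,3S,5R)-5-[(R)-hydroxy{4-(TBSO)phenyl}methyl]-3-(prop-2-en-1-yl)-2-[4-(TBSO)phenyl]oxane
Conditions: Ph3PCH3Br (3.5 equiv), NaN(SiMe3)2 (3.3 equiv), THF, 0 °C → rt
Reagents that add atoms: methyltriphenylphosphonium bromide C[P+](c1ccccc1)(c1ccccc1)c1ccccc1.[Br-]
Why: Wittig methylenation of the aldehyde (excess ylide tolerates the free hydroxyl as its alkoxide) gives the terminal alkene without touching C3, which is β to the carbonyl.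

**Step 11**
Reactants: 20 C3-allyl oxane; 21 4-ethenylphenyl acetate
Product: 22 4-[(1E)-3-{(2R,3S,5R)-5-[(R)-hydroxy{4-(TBSO)phenyl}methyl]-2-[4-(TBSO)phenyl]oxan-3-yl}prop-1-en-1-yl]phenyl acetate
Conditions: 21 (5 equiv), second-generation Hoveyda–Grubbs catalyst (5 mol%), CH2Cl2, 40 °C
Reagents that add atoms: none
Why: Olefin cross-metathesis of the terminal alkene with the styrene gives the (E)-styrenyl alkene (E strongly favoured for styrene partners, ethene lost) and completes the cinnamyl arm.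

**Step 12**
Reactants: 22 protected precursor
Product: 23 4-[(1E)-3-{(2R,3S,5R)-5-[(R)-hydroxy(4-hydroxyphenyl)methyl]-2-(4-hydroxyphenyl)oxan-3-yl}prop-1-en-1-yl]phenol (target CNP0182155.1)
Conditions: K2CO3, MeOH, rt; aq. NH4Cl work-up
Reagents that add atoms: none
Why: Base-mediated methanolysis cleaves the aryl acetate (transesterification) and both aryl silyl ethers (phenoxide leaves from silicon) at room temperature without touching the benzylic ether, the benzylic alcohol or any stereocentre.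

## Compound list

1 | (Z)-but-2-ene-1,4-diol | OC/C=C\CO | starting material
2 | N,N-diisopropylcarbamoyl chloride | CC(C)N(C(C)C)C(Cl)=O | starting material
3 | (Z)-but-2-ene-1,4-diyl bis(N,N-diisopropylcarbamate) | CC(C)N(C(C)C)C(=O)OC/C=C\COC(=O)N(C(C)C)C(C)C | intermediate
4 | (R)-4-benzyl-1,3-oxazolidin-2-one | O=C1N[C@H](Cc2ccccc2)CO1 | starting material
5 | pent-4-enoyl chloride | C=CCCC(Cl)=O | starting material
6 | (R)-4-benzyl-3-(pent-4-enoyl)-1,3-oxazolidin-2-one | C=CCCC(=O)N1[C@H](Cc2ccccc2)COC1=O | intermediate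
7 | (E)-6-[(R)-4-benzyl-2-oxo-1,3-oxazolidin-3-yl]-6-oxohex-2-en-1-yl N,N-diisopropylcarbamate | CC(C)N(C(C)C)C(=O)OC/C=C/CCC(=O)N1[C@H](Cc2ccccc2)COC1=O | intermediate
8 | 4-[(tert-butyldimethylsilyl)oxy]benzaldehyde | O=Cc1ccc(O[Si](C)(C)C(C)(C)C)cc1 | starting material
9 | 6-O-trimethylsilyl ether of 10 | CC(C)N(C(C)C)C(=O)OC/C=C/C[C@@H]([C@@H](O[Si](C)(C)C)c1ccc(O[Si](C)(C)C(C)(C)C)cc1)C(=O)N1[C@H](Cc2ccccc2)COC1=O | intermediate
10 | (2E,5S,6R)-5-[(R)-4-benzyl-2-oxo-1,3-oxazolidine-3-carbonyl]-6-hydroxy-6-[4-(TBSO)phenyl]hex-2-en-1-yl N,N-diisopropylcarbamate (anti-aldol adduct) | CC(C)N(C(C)C)C(=O)OC/C=C/C[C@@H]([C@@H](O)c1ccc(O[Si](C)(C)C(C)(C)C)cc1)C(=O)N1[C@H](Cc2ccccc2)COC1=O | intermediate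
11 | (2E,5R,6R)-6-hydroxy-5-(hydroxymethyl)-6-[4-(TBSO)phenyl]hex-2-en-1-yl N,N-diisopropylcarbamate | CC(C)N(C(C)C)C(=O)OC/C=C/C[C@@H]([C@@H](O)c1ccc(O[Si](C)(C)C(C)(C)C)cc1)CO | intermediate
12 | (2E,5R,6R)-6-(TESO)-5-[(TESO)methyl]-6-[4-(TBSO)phenyl]hex-2-en-1-yl N,N-diisopropylcarbamate | CC(C)N(C(C)C)C(=O)OC/C=C/C[C@@H]([C@@H](O[Si](CC)(CC)CC)c1ccc(O[Si](C)(C)C(C)(C)C)cc1)CO[Si](CC)(CC)CC | intermediate
13 | (1R)-1-lithio derivative of 12, held as its (+)-sparteine complex | [Li][C@@H](OC(=O)N(C(C)C)C(C)C)/C=C/C[C@@H]([C@@H](O[Si](CC)(CC)CC)c1ccc(O[Si](C)(C)C(C)(C)C)cc1)CO[Si](CC)(CC)CC | intermediate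
14 | (1S)-1-(triisopropoxytitanio) derivative of 12 | CC(C)O[Ti](OC(C)C)(OC(C)C)[C@H](OC(=O)N(C(C)C)C(C)C)/C=C/C[C@@H]([C@@H](O[Si](CC)(CC)CC)c1ccc(O[Si](C)(C)C(C)(C)C)cc1)CO[Si](CC)(CC)CC | intermediate
15 | (1Z,3R,5R,6R)-3-[(R)-hydroxy{4-(TBSO)phenyl}methyl]-6-(TESO)-5-[(TESO)methyl]-6-[4-(TBSO)phenyl]hex-1-en-1-yl N,N-diisopropylcarbamate | CC(C)N(C(C)C)C(=O)O/C=C\[C@H]([C@@H](O)c1ccc(O[Si](C)(C)C(C)(C)C)cc1)C[C@@H]([C@@H](O[Si](CC)(CC)CC)c1ccc(O[Si](C)(C)C(C)(C)C)cc1)CO[Si](CC)(CC)CC | intermediate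
16 | (1Z,3R,5R,6R)-6-hydroxy-3-[(R)-hydroxy{4-(TBSO)phenyl}methyl]-5-(hydroxymethyl)-6-[4-(TBSO)phenyl]hex-1-en-1-yl N,N-diisopropylcarbamate | CC(C)N(C(C)C)C(=O)O/C=C\[C@H]([C@@H](O)c1ccc(O[Si](C)(C)C(C)(C)C)cc1)C[C@@H]([C@@H](O)c1ccc(O[Si](C)(C)C(C)(C)C)cc1)CO | intermediate
17 | primary 4-methylbenzenesulfonate of 16 (on the 5-CH2OH group) | CC(C)N(C(C)C)C(=O)O/C=C\[C@H]([C@@H](O)c1ccc(O[Si](C)(C)C(C)(C)C)cc1)C[C@@H]([C@@H](O)c1ccc(O[Si](C)(C)C(C)(C)C)cc1)COS(=O)(=O)c1ccc(C)cc1 | intermediate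
18 | (Z)-2-{(2R,3R,5R)-5-[(R)-hydroxy{4-(TBSO)phenyl}methyl]-2-[4-(TBSO)phenyl]oxan-3-yl}ethenyl N,N-diisopropylcarbamate (all-cis ring; the C3 label is R only because of CIP priorities) | CC(C)N(C(C)C)C(=O)O/C=C\[C@H]1C[C@@H]([C@@H](O)c2ccc(O[Si](C)(C)C(C)(C)C)cc2)CO[C@H]1c1ccc(O[Si](C)(C)C(C)(C)C)cc1 | intermediate
19 | 2-{(2R,3R,5R)-5-[(R)-hydroxy{4-(TBSO)phenyl}methyl]-2-[4-(TBSO)phenyl]oxan-3-yl}acetaldehyde | O=CC[C@H]1C[C@@H]([C@@H](O)c2ccc(O[Si](C)(C)C(C)(C)C)cc2)CO[C@H]1c1ccc(O[Si](C)(C)C(C)(C)C)cc1 | intermediate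
20 | (2R,3S,5R)-5-[(R)-hydroxy{4-(TBSO)phenyl}methyl]-3-(prop-2-en-1-yl)-2-[4-(TBSO)phenyl]oxane | C=CC[C@H]1C[C@@H]([C@@H](O)c2ccc(O[Si](C)(C)C(C)(C)C)cc2)CO[C@H]1c1ccc(O[Si](C)(C)C(C)(C)C)cc1 | intermediate
21 | 4-ethenylphenyl acetate (4-acetoxystyrene) | CC(=O)Oc1ccc(C=C)cc1 | starting material
22 | 4-[(1E)-3-{(2R,3S,5R)-5-[(R)-hydroxy{4-(TBSO)phenyl}methyl]-2-[4-(TBSO)phenyl]oxan-3-yl}prop-1-en-1-yl]phenyl acetate | CC(=O)Oc1ccc(/C=C/C[C@H]2C[C@@H]([C@@H](O)c3ccc(O[Si](C)(C)C(C)(C)C)cc3)CO[C@H]2c2ccc(O[Si](C)(C)C(C)(C)C)cc2)cc1 | intermediate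
23 | 4-[(1E)-3-{(2R,3S,5R)-5-[(R)-hydroxy(4-hydroxyphenyl)methyl]-2-(4-hydroxyphenyl)oxan-3-yl}prop-1-en-1-yl]phenol | Oc1ccc(/C=C/C[C@H]2C[C@@H]([C@@H](O)c3ccc(O)cc3)CO[C@H]2c2ccc(O)cc2)cc1 | target

## Step count and risks

Total: 12 steps. Longest linear sequence: 11 steps (steps 2–12); step 1 is a one-step side branch.

**Step 7 (most likely to fail).** The lithium–diamine complex of this γ-branched, non-crystallising carbamate may form or equilibrate with low selectivity. The two anti adducts, epimeric at both C2 and C3, would then form in a poor ratio. A [1,5]-silyl shift to the carbanion is also possible. The (E)-alkene purity of 12 limits the anti:syn ratio. The choice of (+)-sparteine rests on the (S)-lithium/inversion model for simple (E)-alkenyl carbamates and should be confirmed on the first batch.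
Fallback: set out from 12 and deprotonate with n-BuLi/TMEDA in toluene at −78 °C to give the racemic lithium carbanion TMEDA complex F1. Transmetalate it with chloro(cyclopentadienyl)[(4S,5S)-2,2-dimethyl-α,α,α′,α′-tetraphenyl-1,3-dioxolane-4,5-dimethanolato]titanium to the chiral α-carbamoyloxyallyl titanium complex F2. Its α-epimers interconvert by 1,3-metal shift, so the chiral ligand, not the deprotonation, chooses the aldehyde face, and the chair transition state passes that sense on to C3. The ligand antipode is taken here as (4S,5S), chosen to deliver the allyl unit to the Re face of 8. Addition to 8 gives 15, and the route is rejoined there; the acetic acid stage then gives 16.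

**Step 8.** With three free hydroxyls, over-sulfonylation or closure of the other benzylic alkoxide to an oxetane could compete, and the all-cis chair needed for ring closure is not the most relaxed one.
Fallback: set out from 15, isolated by leaving out the acetic acid stage of step 7. PPTS in MeOH–CH2Cl2 at −10 °C cleaves only the primary TES ether and gives the mono-triethylsilyl diol F3. TsCl/pyridine gives its primary tosylate F4. KN(SiMe3)2 then closes the ring with only one alkoxide available and gives the oxane carbinol triethylsilyl ether F5. AcOH–THF–H2O removes the last TES group and returns to the route at 18.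

**Step 9.** The electron-poor enol carbamate may resist mercury catalysis at acetic acid strength. Stronger acid would risk ionising the cis-2-aryl benzylic ether and epimerising C2.
Fallback: set out from 18 and treat with MeLi (4 equiv, THF, −78 → 0 °C). Nucleophilic attack at the carbamoyl carbonyl, instead of electrophilic activation of the alkene, releases the dilithium enolate alkoxide F6. Inverse quench into AcOH/THF at −78 °C gives 19, where the route is rejoined.

## Further compounds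

F1 | step 7 | racemic 1-lithio derivative of 12 as its TMEDA complex | [Li]C(OC(=O)N(C(C)C)C(C)C)/C=C/C[C@@H]([C@@H](O[Si](CC)(CC)CC)c1ccc(O[Si](C)(C)C(C)(C)C)cc1)CO[Si](CC)(CC)CC
F2 | step 7 | cyclopentadienyl[(4S,5S)-TADDOLato]titanium bound to C1 of the carbamate 12 (α-epimers interconverting) | CC1(C)O[C@H](C(O2)(c3ccccc3)c3ccccc3)[C@@H](C(O[Ti]2(C2C=CC=C2)C(OC(=O)N(C(C)C)C(C)C)/C=C/C[C@@H]([C@@H](O[Si](CC)(CC)CC)c2ccc(O[Si](C)(C)C(C)(C)C)cc2)CO[Si](CC)(CC)CC)(c3ccccc3)c3ccccc3)O1
F3 | step 8 | (1Z,3R,5R,6R)-3-[(R)-hydroxy{4-(TBSO)phenyl}methyl]-5-(hydroxymethyl)-6-(TESO)-6-[4-(TBSO)phenyl]hex-1-en-1-yl N,N-diisopropylcarbamate | CC(C)N(C(C)C)C(=O)O/C=C\[C@H]([C@@H](O)c1ccc(O[Si](C)(C)C(C)(C)C)cc1)C[C@@H]([C@@H](O[Si](CC)(CC)CC)c1ccc(O[Si](C)(C)C(C)(C)C)cc1)CO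
F4 | step 8 | primary 4-methylbenzenesulfonate of F3 | CC(C)N(C(C)C)C(=O)O/C=C\[C@H]([C@@H](O)c1ccc(O[Si](C)(C)C(C)(C)C)cc1)C[C@@H]([C@@H](O[Si](CC)(CC)CC)c1ccc(O[Si](C)(C)C(C)(C)C)cc1)COS(=O)(=O)c1ccc(C)cc1
F5 | step 8 | carbinol O-triethylsilyl ether of 18 | CC(C)N(C(C)C)C(=O)O/C=C\[C@H]1C[C@@H]([C@@H](O[Si](CC)(CC)CC)c2ccc(O[Si](C)(C)C(C)(C)C)cc2)CO[C@H]1c1ccc(O[Si](C)(C)C(C)(C)C)cc1
F6 | step 9 | dilithium (Z)-enolate alkoxide derived from 18 | [Li]O/C=C\[C@H]1C[C@@H]([C@@H](O[Li])c2ccc(O[Si](C)(C)C(C)(C)C)cc2)CO[C@H]1c1ccc(O[Si](C)(C)C(C)(C)C)cc1
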